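The route rests on cutting the C3–C4 bond and the ring-fusion bond C4a–C8a of the chromene-2,7-dione. The feature exploited is the 1,3,5-tricarbonyl pattern of the carbocycle (C5, C7, C8a around quaternary C8), which lets this ring be stored as a 6-styryl-2H-pyran-2,4(3H)-dione whose enol-lactone C–O bond is absent from the target. In one flask a catalyst-controlled 1,6-Michael addition of Meldrum's acid to the styryl terminus forms C3–C4 and sets C4; methoxide then opens the enol lactone and a Dieckmann closure forms C4a–C8a; decarboxylative lactonization closes the lactone. A final C6 acylation completes the target.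

Key step: step 3

Remark: positions are named by the chromene numbering of the target (O1, C2, C3, C4, C4a, C5 to C8, C8a), also in the pyranone and open-chain precursors; enolised di- and triketones are drawn as one tautomer.
Remark: (2R)-2-methylbutanoic acid and the cinchona amine–squaramide catalysts are taken as commercially available.

Step 1
Reactants: 1 4-hydroxy-6-methyl-2H-pyran-2-one; 2 3-methylbut-2-en-1-yl acetate (prenyl acetate)
Product: 4 6-methyl-3,3-bis(3-methylbut-2-en-1-yl)-2H-pyran-2,4(3H)-dione, via monoprenyl pyranone 3 (not isolated)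
Conditions: 2 (2.4 equiv), Pd(PPh3)4 (5 mol %), Et3N (2.5 equiv), THF, 50 °C
Reagents that add atoms: none
Why: Tsuji–Trost allylation: the vinylogous acid 1 and then 3 should be C-allylated at the carbon between the two oxygenated carbons by the π-prenyl palladium complex at its unhindered CH2 terminus, and any O-prenyl ether should re-ionise under zerovalent palladium so that material funnels to the quaternary dione 4, which has no acidic hydrogen left.

Step 2
Reactants: 4 6-methyl-3,3-bis(3-methylbut-2-en-1-yl)-2H-pyran-2,4(3H)-dione; 5 benzaldehyde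
Product: 8 3,3-bis(3-methylbut-2-en-1-yl)-6-[(E)-2-phenylethenyl]-2H-pyran-2,4(3H)-dione, via aldol adduct 6 (not isolated), via mesylate 7 (not isolated)
Conditions: LiN(SiMe3)2 (1.1 equiv), THF, −78 °C; 5 (1.2 equiv); MsCl (1.3 equiv), −78 → 0 °C; DBU (2.5 equiv), 0 → 23 °C
Reagents that add atoms: none
Why: Vinylogous aldol condensation: the 6-methyl group is the only enolisable site of 4, its lithium dienolate should add to 5 through the exocyclic carbon as the dienolates of 6-methyl-1,3-dioxin-4-ones do, and E1cB loss of mesylate should give the conjugated E alkene under thermodynamic control.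

Step 3
Reactants: 8 3,3-bis(3-methylbut-2-en-1-yl)-6-[(E)-2-phenylethenyl]-2H-pyran-2,4(3H)-dione; 9 2,2-dimethyl-1,3-dioxane-4,6-dione (Meldrum's acid)
Product: 13 (4S)-5-hydroxy-8,8-bis(3-methylbut-2-en-1-yl)-4-phenyl-3,4-dihydro-2H-chromene-2,7(8H)-dione, via Michael adduct 10 (not isolated), via ring-opened diketo ester 11 (not isolated), via trione 12 (not isolated)
Conditions: 9 (1.3 equiv), cinchona-derived tertiary amine–squaramide (10 mol %, the pseudo-enantiomer that gives 4S), toluene, 0 → 23 °C; then NaOMe (6 equiv), THF–MeOH, 0 → 45 °C; then aq HCl to pH 2, extraction, toluene, 85 °C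
Reagents that add atoms: none
Why: The chiral ammonium–squaramide ion pair should add the anion of 9 to the styryl terminus C4 of 8 (vinylogous 1,6-Michael addition, the reaction type known for styryl-substituted electron-poor heterocycles under bifunctional cinchona catalysis), which forms C3–C4 and turns the vinylic C4a into an enolisable CH2 in 10. Methoxide then opens the enol lactone at C8a to 11 and the terminal carbanion of the diketone dianion closes C4a onto the freed ester (Dieckmann condensation, 6-exo-trig), the alkoxide-induced isomerisation known for pyran-2,4-diones to cyclohexane-1,3,5-triones. Under base the Meldrum's acid unit is an anion that can neither leave (no retro-Michael, so C4 keeps its configuration) nor be attacked by the diketonate. After acidification the hydroxyl on C8a of the C4a=C8a enol in 12 attacks a dioxanedione carbonyl (6-exo-trig) and acetone and CO2 are lost, the standard decarboxylative lactonisation of enol–Meldrum's acid adducts. The only new stereocentre, C4, is set in the addition by the catalyst, and its pseudo-enantiomer is chosen to give S. Needed are attack at C4 and not at the acyloxy-bearing ring carbon or the lactone carbonyl, which the soft nucleophile and the quaternary carbon next to the lactone carbonyl should secure, and lactone closure on the oxygen at C8a and not at C5, which should be favoured because only it keeps the C5–C6–C7 vinylogous acid.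

Step 4
Reactants: 13 (4S)-5-hydroxy-8,8-bis(3-methylbut-2-en-1-yl)-4-phenyl-3,4-dihydro-2H-chromene-2,7(8H)-dione; 14 (2R)-2-methylbutanoic acid
Product: 16 (4S)-5-hydroxy-6-[(2R)-2-methylbutanoyl]-8,8-bis(3-methylbut-2-en-1-yl)-4-phenyl-3,4-dihydro-2H-chromene-2,7(8H)-dione, via enol ester 15 (not isolated)
Conditions: 14 (1.2 equiv), EDC·HCl (1.3 equiv), DMAP (1.5 equiv), CH2Cl2, 0 → 23 °C
Reagents that add atoms: none
Why: Carbodiimide O-acylation of the vinylogous acid 13 to enol ester 15 and DMAP-mediated O-to-C acyl migration (the rearrangement used for 2-acylcyclohexane-1,3-diones) should place the acyl group on C6, the only free nucleophilic carbon, with the chelated enolised triketone as driving force; the stereocentre of 14 should be carried through because neither an acid chloride nor a strong base is used.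

Compound list
1 | 4-hydroxy-6-methyl-2H-pyran-2-one (triacetic acid lactone) | CC1=CC(O)=CC(=O)O1 | starting material
2 | 3-methylbut-2-en-1-yl acetate (prenyl acetate) | CC(=O)OCC=C(C)C | starting material
3 | 4-hydroxy-6-methyl-3-(3-methylbut-2-en-1-yl)-2H-pyran-2-one | CC1=CC(O)=C(CC=C(C)C)C(=O)O1 | intermediate
4 | 6-methyl-3,3-bis(3-methylbut-2-en-1-yl)-2H-pyran-2,4(3H)-dione | CC1=CC(=O)C(CC=C(C)C)(CC=C(C)C)C(=O)O1 | intermediate
5 | benzaldehyde | O=Cc1ccccc1 | starting material
6 | 6-(2-hydroxy-2-phenylethyl)-3,3-bis(3-methylbut-2-en-1-yl)-2H-pyran-2,4(3H)-dione (racemic, present as its lithium alkoxide) | OC(CC1=CC(=O)C(CC=C(C)C)(CC=C(C)C)C(=O)O1)c1ccccc1 | intermediate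
7 | 2-[3,3-bis(3-methylbut-2-en-1-yl)-2,4-dioxo-3,4-dihydro-2H-pyran-6-yl]-1-phenylethyl methanesulfonate (racemic) | CS(=O)(=O)OC(CC1=CC(=O)C(CC=C(C)C)(CC=C(C)C)C(=O)O1)c1ccccc1 | intermediate
8 | 3,3-bis(3-methylbut-2-en-1-yl)-6-[(E)-2-phenylethenyl]-2H-pyran-2,4(3H)-dione | O=C1OC(/C=C/c2ccccc2)=CC(=O)C1(CC=C(C)C)CC=C(C)C | intermediate
9 | 2,2-dimethyl-1,3-dioxane-4,6-dione (Meldrum's acid) | CC1(C)OC(=O)CC(=O)O1 | starting material
10 | 5-[(1S)-2-[3,3-bis(3-methylbut-2-en-1-yl)-2,4-dioxo-3,4-dihydro-2H-pyran-6-yl]-1-phenylethyl]-2,2-dimethyl-1,3-dioxane-4,6-dione | CC1(C)OC(=O)C([C@H](CC2=CC(=O)C(CC=C(C)C)(CC=C(C)C)C(=O)O2)c2ccccc2)C(=O)O1 | intermediate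
11 | methyl (7S)-7-(2,2-dimethyl-4,6-dioxo-1,3-dioxan-5-yl)-2,2-bis(3-methylbut-2-en-1-yl)-3,5-dioxo-7-phenylheptanoate | COC(=O)C(CC=C(C)C)(CC=C(C)C)C(=O)CC(=O)C[C@H](c1ccccc1)C1C(=O)OC(C)(C)OC1=O | intermediate
12 | 5-[(S)-[2-hydroxy-3,3-bis(3-methylbut-2-en-1-yl)-4,6-dioxocyclohex-1-en-1-yl](phenyl)methyl]-2,2-dimethyl-1,3-dioxane-4,6-dione (one enol tautomer of the trione) | CC(C)=CCC1(CC=C(C)C)C(=O)CC(=O)C([C@H](c2ccccc2)C2C(=O)OC(C)(C)OC2=O)=C1O | intermediate
13 | (4S)-5-hydroxy-8,8-bis(3-methylbut-2-en-1-yl)-4-phenyl-3,4-dihydro-2H-chromene-2,7(8H)-dione | O=C1C=C(O)C2=C(OC(=O)C[C@H]2c2ccccc2)C1(CC=C(C)C)CC=C(C)C | intermediate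
14 | (2R)-2-methylbutanoic acid | CC[C@@H](C)C(=O)O | starting material
15 | (4S)-8,8-bis(3-methylbut-2-en-1-yl)-2,7-dioxo-4-phenyl-3,4,7,8-tetrahydro-2H-chromen-5-yl (2R)-2-methylbutanoate | CC[C@@H](C)C(=O)OC1=CC(=O)C(CC=C(C)C)(CC=C(C)C)C2=C1[C@H](c1ccccc1)CC(=O)O2 | intermediate
16 | (4S)-5-hydroxy-6-[(2R)-2-methylbutanoyl]-8,8-bis(3-methylbut-2-en-1-yl)-4-phenyl-3,4-dihydro-2H-chromene-2,7(8H)-dione | CC[C@@H](C)C(=O)C1=C(O)C2=C(OC(=O)C[C@H]2c2ccccc2)C(CC=C(C)C)(CC=C(C)C)C1=O | target

Total step count: 4. Longest linear sequence: 4 steps (1 → 4 → 8 → 13 → 16).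

Steps most likely to fail

First, step 3. The 1,6-addition may be slow or show poor facial selectivity, because the nucleophile is weak and the reacting carbon is remote from the catalyst binding site. The enol lactone may be opened by the nucleophile or the amine before addition, the hindered C4a–C8a closure may stall, and the lactone may close on the other enol oxygen. The fallback sets out from 4 and comes back at 13. NaOMe in MeOH–THF should open the enol lactone of 4 to methyl 2,2-bis(3-methylbut-2-en-1-yl)-3,5-dioxohexanoate F1, which is not isolated and should close by Dieckmann condensation of its terminal methyl group onto the ester to the symmetric 3,5-dihydroxy-4,4-bis(3-methylbut-2-en-1-yl)cyclohexa-2,5-dien-1-one F2, the dienol of the 1,3,5-trione. F2 is then annulated with (E)-cinnamic anhydride under isothiourea catalysis (the enantiomer of HyperBTM that gives 4S, iPr2NEt, CH2Cl2). This is a Michael addition–lactonisation through the α,β-unsaturated acyl ammonium ion; it builds C4–C4a and the lactone C–O bond in place of C3–C4 and should give 13.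

Second, step 1. The allylation may stop after the first prenyl group, O-prenylation may fail to revert, or the π-prenyl complex may be attacked at its tertiary terminus. The fallback sets out from 2 and comes back at 4. Ethyl acetoacetate is prenylated twice with 2 (NaH, Pd(PPh3)4, THF) to ethyl 2-acetyl-5-methyl-2-(3-methylbut-2-en-1-yl)hex-4-enoate F3. Its kinetic enolate (LiN(iPr)2, THF, −78 °C) is acylated with N-methoxy-N-methylacetamide to ethyl 2,2-bis(3-methylbut-2-en-1-yl)-3,5-dioxohexanoate F4. Acid-catalysed enol lactonisation (pyridinium p-toluenesulfonate, toluene, reflux with removal of ethanol) should close F4 to 4.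

Third, step 2. The amide base or the aldolate may attack the enol lactone, the dienolate may react through the ring carbon instead of the exocyclic carbon, or retro-aldol cleavage may precede mesylation. The fallback sets out from 4 and comes back at 8. The dienolate of 4 (LiN(iPr)2, 2 equiv, THF, −78 °C) is phosphorylated at the exocyclic carbon with ClP(O)(OEt)2 to diethyl {[3,3-bis(3-methylbut-2-en-1-yl)-2,4-dioxo-3,4-dihydro-2H-pyran-6-yl]methyl}phosphonate F5. A Horner–Wadsworth–Emmons olefination of F5 with 5 (LiCl, DBU, MeCN) should give 8 as the E alkene.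

Further compounds
F1 | step 3 | methyl 2,2-bis(3-methylbut-2-en-1-yl)-3,5-dioxohexanoate | COC(=O)C(CC=C(C)C)(CC=C(C)C)C(=O)CC(C)=O
F2 | step 3 | 3,5-dihydroxy-4,4-bis(3-methylbut-2-en-1-yl)cyclohexa-2,5-dien-1-one | O=C1C=C(O)C(CC=C(C)C)(CC=C(C)C)C(O)=C1
F3 | step 1 | ethyl 2-acetyl-5-methyl-2-(3-methylbut-2-en-1-yl)hex-4-enoate | CCOC(=O)C(CC=C(C)C)(CC=C(C)C)C(C)=O
F4 | step 1 | ethyl 2,2-bis(3-methylbut-2-en-1-yl)-3,5-dioxohexanoate | CCOC(=O)C(CC=C(C)C)(CC=C(C)C)C(=O)CC(C)=O
F5 | step 2 | diethyl {[3,3-bis(3-methylbut-2-en-1-yl)-2,4-dioxo-3,4-dihydro-2H-pyran-6-yl]methyl}phosphonate | CCOP(=O)(OCC)CC1=CC(=O)C(CC=C(C)C)(CC=C(C)C)C(=O)O1
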